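Everything rests on cutting the C2–C3 bond of pyranone ring C. In the forward sense, ring C is closed by an enantioselective dirhodium-carbenoid insertion of C3 into one of the two C2–H bonds of an acyclic aryl benzyl ether. The step exploits the fact that C2–H is benzylic to the electron-rich ring B and alpha to O1, and lies 1,6 to C3 while O1 itself blocks five-membered closure. One operation thus forms the C2–C3 bond, ring C and the C2 (S) stereocentre. The precursor is an α-diazoketone built from 2',6'-dihydroxy-4'-methoxyacetophenone and 2-geranylveratryl alcohol, with O5 masked as a triisopropylsilyl ether.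

Key step: step 5

Remark on numbering: flavanone locants (O1, C2, C3, C4, C4a, C5 to C8, C8a; ring B primed) are used for all intermediates, acyclic ones included.

Assumption: the enantiomer of Rh2(PTTL)4 that delivers the 2S product in this 1,6-insertion can be chosen by trial.

Step 1
Reactants: 1 (3,4-dimethoxyphenyl)methanol (veratryl alcohol); 2 (2E)-1-bromo-3,7-dimethylocta-2,6-diene (geranyl bromide)
Product: 5 {2-[(2E)-3,7-dimethylocta-2,6-dien-1-yl]-3,4-dimethoxyphenyl}methanol, via dilithio species 3 (not isolated), via arylcopper 4 (not isolated)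
Conditions: n-BuLi (2.2 equiv), THF, 0 °C → rt; CuBr·SMe2 (1.1 equiv), −40 °C; 2, −40 °C → rt; aq. NH4Cl
Reagents that add atoms: none
Why: Directed ortho-metalation followed by copper-mediated allylic substitution: the lithium alkoxide and the 3-methoxy group jointly direct n-BuLi to C2 of 1, and the arylcopper formed on transmetalation should attack the unhindered primary carbon of 2 in SN2 fashion, which keeps the E alkene and leaves the tertiary terminus untouched.

Step 2
Reactants: 5 {2-[(2E)-3,7-dimethylocta-2,6-dien-1-yl]-3,4-dimethoxyphenyl}methanol; 6 1-(2,6-dihydroxy-4-methoxyphenyl)ethan-1-one (1.3 equiv)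
Product: 7 1-[2-({2-[(2E)-3,7-dimethylocta-2,6-dien-1-yl]-3,4-dimethoxyphenyl}methoxy)-6-hydroxy-4-methoxyphenyl]ethan-1-one
Conditions: PPh3, DIAD, THF, 0 °C → rt
Reagents that add atoms: none
Why: Mitsunobu etherification: the phosphonium-activated primary benzylic alcohol is displaced by one of the two equivalent, acidic phenols of 6 under neutral conditions, and the remaining phenol, locked in a hydrogen bond to the ketone and flanked by the new ether, should resist a second alkylation.

Step 3
Reactants: 7 1-[2-({2-[(2E)-3,7-dimethylocta-2,6-dien-1-yl]-3,4-dimethoxyphenyl}methoxy)-6-hydroxy-4-methoxyphenyl]ethan-1-one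
Product: 8 1-[2-({2-[(2E)-3,7-dimethylocta-2,6-dien-1-yl]-3,4-dimethoxyphenyl}methoxy)-4-methoxy-6-(triisopropylsilyloxy)phenyl]ethan-1-one
Conditions: TIPSOTf, 2,6-lutidine, CH2Cl2, 0 °C → rt
Reagents that add atoms: triisopropylsilyl trifluoromethanesulfonate (TIPSOTf), CC(C)[Si](OS(=O)(=O)C(F)(F)F)(C(C)C)C(C)C
Why: Silylation of a phenol with a silyl triflate: the reagent is electrophilic enough to overcome the hydrogen bond to the ketone, and the triisopropylsilyl ether removes the O–H bond that would otherwise trap the carbenoid of step 5 while offering no C–H bond alpha to oxygen.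

Step 4
Reactants: 8 1-[2-({2-[(2E)-3,7-dimethylocta-2,6-dien-1-yl]-3,4-dimethoxyphenyl}methoxy)-4-methoxy-6-(triisopropylsilyloxy)phenyl]ethan-1-one
Product: 11 2-diazo-1-[2-({2-[(2E)-3,7-dimethylocta-2,6-dien-1-yl]-3,4-dimethoxyphenyl}methoxy)-4-methoxy-6-(triisopropylsilyloxy)phenyl]ethan-1-one, via lithium enolate 9 (not isolated), via trifluoroacetyl diketone 10 (not isolated)
Conditions: LiN(SiMe3)2, THF, −78 °C; CF3CO2CH2CF3, −78 °C; cold 1 M HCl wash; then MsN3, Et3N, H2O (1 equiv), MeCN, rt
Reagents that add atoms: methanesulfonyl azide, CS(=O)(=O)N=[N+]=[N-]; 2,2,2-trifluoroethyl trifluoroacetate, O=C(OCC(F)(F)F)C(F)(F)F (its trifluoroacetyl group is carried only by 10)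
Why: Detrifluoroacetylative diazo transfer (a deacylative Regitz diazo transfer): the kinetic lithium enolate 9 is C-acylated by the trifluoroacetate to the activated diketone 10, which accepts the diazo group from the sulfonyl azide and loses its trifluoroacetyl group as the N-acylsulfonamide, so that the terminal diazoketone forms without an acid chloride or diazomethane and at temperatures where the aryl silyl ether should stay in place.

Step 5
Reactants: 11 2-diazo-1-[2-({2-[(2E)-3,7-dimethylocta-2,6-dien-1-yl]-3,4-dimethoxyphenyl}methoxy)-4-methoxy-6-(triisopropylsilyloxy)phenyl]ethan-1-one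
Product: 12 (2S)-2-{2-[(2E)-3,7-dimethylocta-2,6-dien-1-yl]-3,4-dimethoxyphenyl}-7-methoxy-5-(triisopropylsilyloxy)-2,3-dihydro-4H-chromen-4-one
Conditions: Rh2(PTTL)4 (dirhodium tetrakis[N-phthaloyl-tert-leucinate], 2 mol %, the antipode that furnishes 12), CH2Cl2, 4 Å MS, slow addition of 11 at high dilution, 0 °C → rt
Reagents that add atoms: none
Why: Rh2(PTTL)4 extrudes N2 from 11 to give an electrophilic rhodium carbenoid at C3, which engages a C2–H bond in a three-centre, hydride-transfer-like transition state and forms the C3–C2 bond with release of the catalyst. The closest known reaction type is the enantioselective intramolecular carbenoid C–H insertion of 2-alkoxyaryl α-diazoketones to chroman-4-ones under chiral dirhodium carboxylates. Ring C closes as a six-membered ring by 1,6-insertion (C3–C4–C4a–C8a–O1–C2), the normally preferred 1,5-mode being impossible because that position is O1, which carries no hydrogen. The C2 stereocentre is set under catalyst control, the phthalimido wall of the tert-leucinate ligands differentiating the two enantiotopic C2–H bonds. The step needs C–H insertion to outrun oxonium ylide formation at O1 (which would lead to a [1,2]-benzyl shift), attack on O5 and cyclopropanation of the geranyl alkenes. The substrate should secure this through a C2–H bond that is both alpha to O1 and benzylic to ring B (4'-methoxy para to C2), an O1 lone pair deactivated by conjugation with the ortho acyl group, a bulky silyl group on O5 without alpha C–H bonds, and alkenes reachable only through rings of ten or more atoms, with slow addition suppressing bimolecular pathways.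

Step 6
Reactants: 12 (2S)-2-{2-[(2E)-3,7-dimethylocta-2,6-dien-1-yl]-3,4-dimethoxyphenyl}-7-methoxy-5-(triisopropylsilyloxy)-2,3-dihydro-4H-chromen-4-one
Product: 13 (2S)-2-{2-[(2E)-3,7-dimethylocta-2,6-dien-1-yl]-3,4-dimethoxyphenyl}-5-hydroxy-7-methoxy-2,3-dihydro-4H-chromen-4-one
Conditions: HF·pyridine, pyridine, THF, 0 °C → rt
Reagents that add atoms: none
Why: Fluoride-driven cleavage of the aryl silyl ether (formation of the strong Si–F bond) under buffered, non-basic conditions, which should leave the geranyl alkenes intact and avoid the base-induced retro-oxa-Michael ring opening through which flavanones racemise, so the C2 configuration set in step 5 is carried into 13.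

Compound list
1 | (3,4-dimethoxyphenyl)methanol (veratryl alcohol) | COc1ccc(CO)cc1OC | starting material
2 | (2E)-1-bromo-3,7-dimethylocta-2,6-diene (geranyl bromide) | BrC/C=C(\C)CCC=C(C)C | starting material
3 | lithium (2-lithio-3,4-dimethoxyphenyl)methanolate (dilithio species) | [Li]OCc1ccc(OC)c(OC)c1[Li] | intermediate (not isolated)
4 | lithium (2-cuprio-3,4-dimethoxyphenyl)methanolate (arylcopper) | [Li]OCc1ccc(OC)c(OC)c1[Cu] | intermediate (not isolated)
5 | {2-[(2E)-3,7-dimethylocta-2,6-dien-1-yl]-3,4-dimethoxyphenyl}methanol | COc1ccc(CO)c(C/C=C(\C)CCC=C(C)C)c1OC | intermediate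
6 | 1-(2,6-dihydroxy-4-methoxyphenyl)ethan-1-one | CC(=O)c1c(O)cc(OC)cc1O | starting material
7 | 1-[2-({2-[(2E)-3,7-dimethylocta-2,6-dien-1-yl]-3,4-dimethoxyphenyl}methoxy)-6-hydroxy-4-methoxyphenyl]ethan-1-one | CC(=O)c1c(O)cc(OC)cc1OCc1ccc(OC)c(OC)c1C/C=C(\C)CCC=C(C)C | intermediate
8 | 1-[2-({2-[(2E)-3,7-dimethylocta-2,6-dien-1-yl]-3,4-dimethoxyphenyl}methoxy)-4-methoxy-6-(triisopropylsilyloxy)phenyl]ethan-1-one | CC(=O)c1c(O[Si](C(C)C)(C(C)C)C(C)C)cc(OC)cc1OCc1ccc(OC)c(OC)c1C/C=C(\C)CCC=C(C)C | intermediate
9 | lithium enolate of 8 | C=C(O[Li])c1c(O[Si](C(C)C)(C(C)C)C(C)C)cc(OC)cc1OCc1ccc(OC)c(OC)c1C/C=C(\C)CCC=C(C)C | intermediate (not isolated)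
10 | 1-[2-({2-[(2E)-3,7-dimethylocta-2,6-dien-1-yl]-3,4-dimethoxyphenyl}methoxy)-4-methoxy-6-(triisopropylsilyloxy)phenyl]-4,4,4-trifluorobutane-1,3-dione | O=C(CC(=O)C(F)(F)F)c1c(O[Si](C(C)C)(C(C)C)C(C)C)cc(OC)cc1OCc1ccc(OC)c(OC)c1C/C=C(\C)CCC=C(C)C | intermediate (not isolated)
11 | 2-diazo-1-[2-({2-[(2E)-3,7-dimethylocta-2,6-dien-1-yl]-3,4-dimethoxyphenyl}methoxy)-4-methoxy-6-(triisopropylsilyloxy)phenyl]ethan-1-one | [N-]=[N+]=CC(=O)c1c(O[Si](C(C)C)(C(C)C)C(C)C)cc(OC)cc1OCc1ccc(OC)c(OC)c1C/C=C(\C)CCC=C(C)C | intermediate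
12 | (2S)-2-{2-[(2E)-3,7-dimethylocta-2,6-dien-1-yl]-3,4-dimethoxyphenyl}-7-methoxy-5-(triisopropylsilyloxy)-2,3-dihydro-4H-chromen-4-one | COc1cc(O[Si](C(C)C)(C(C)C)C(C)C)c2c(c1)O[C@H](c1ccc(OC)c(OC)c1C/C=C(\C)CCC=C(C)C)CC2=O | intermediate
13 | (2S)-2-{2-[(2E)-3,7-dimethylocta-2,6-dien-1-yl]-3,4-dimethoxyphenyl}-5-hydroxy-7-methoxy-2,3-dihydro-4H-chromen-4-one | COc1cc(O)c2c(c1)O[C@H](c1ccc(OC)c(OC)c1C/C=C(\C)CCC=C(C)C)CC2=O | target

Total step count: 6. Longest linear sequence: 6 steps (1 → 5 → 7 → 8 → 11 → 12 → 13); partner 6 is commercial.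

Steps most likely to fail

Step 5. The carbenoid may be diverted to the O1 oxonium ylide with subsequent [1,2]-benzyl migration, and the chiral carboxylate may discriminate the two enantiotopic C2–H bonds poorly. The fallback sets out from 11 and returns at 12; it decouples ring closure from stereocontrol. Diazoketone 11 would be decomposed with an achiral dirhodium carboxylate chosen only for insertion chemoselectivity (Rh2(OAc)4, CH2Cl2, slow addition). This should still close ring C through the C3–C2 bond and give racemic 2-{2-[(2E)-3,7-dimethylocta-2,6-dien-1-yl]-3,4-dimethoxyphenyl}-7-methoxy-5-(triisopropylsilyloxy)-2,3-dihydro-4H-chromen-4-one F1. Dehydrogenation with 2-iodoxybenzoic acid (DMSO, 70 °C) should give the flavone 2-{2-[(2E)-3,7-dimethylocta-2,6-dien-1-yl]-3,4-dimethoxyphenyl}-7-methoxy-5-(triisopropylsilyloxy)-4H-chromen-4-one F2. Copper hydride asymmetric conjugate reduction of the chromone (Cu(OAc)2, the DTBM-SEGPHOS antipode that delivers 2S, (EtO)2MeSiH, t-BuOH, toluene), a known route from chromones to chiral chroman-4-ones, should then return 12 without touching the isolated alkenes.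

Step 4. The silyl group may migrate from the phenolic oxygen to the neighbouring lithium enolate oxygen, and C-acylation of the twisted, doubly ortho-substituted enolate may be incomplete. The fallback sets out from 8 and returns at 11; it avoids any anionic enolate. Soft enolisation (TMSOTf, Et3N, CH2Cl2, 0 °C) should give the trimethylsilyl enol ether {1-[2-({2-[(2E)-3,7-dimethylocta-2,6-dien-1-yl]-3,4-dimethoxyphenyl}methoxy)-4-methoxy-6-(triisopropylsilyloxy)phenyl]ethenyloxy}trimethylsilane F3. Bromination with NBS (THF, −78 °C) should give the α-bromoketone 2-bromo-1-[2-({2-[(2E)-3,7-dimethylocta-2,6-dien-1-yl]-3,4-dimethoxyphenyl}methoxy)-4-methoxy-6-(triisopropylsilyloxy)phenyl]ethan-1-one F4. Treatment with N,N'-ditosylhydrazine and DBU (THF, 0 °C) should give 11 by N-alkylation and double sulfinate elimination.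

Step 1. The allylic substitution may leak to attack at the tertiary terminus with erosion of the E geometry, and the lithium alkoxide may be O-alkylated. The fallback sets out from 1 and 2 and returns at 5; it replaces the copper-mediated substitution by a palladium cross-coupling. Directed lithiation of 1 as above and quenching with I2 should give (2-iodo-3,4-dimethoxyphenyl)methanol F5. Displacement of 2 with Bu3SnLi (THF, −78 °C) should give tributyl[(2E)-3,7-dimethylocta-2,6-dien-1-yl]stannane F6. Stille coupling of F5 with F6 (Pd(PPh3)4, CuI, DMF, 60 °C) should give 5 with the linear E-geranyl group.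

Further compounds
F1 | step 5 | racemic 2-{2-[(2E)-3,7-dimethylocta-2,6-dien-1-yl]-3,4-dimethoxyphenyl}-7-methoxy-5-(triisopropylsilyloxy)-2,3-dihydro-4H-chromen-4-one | COc1cc(O[Si](C(C)C)(C(C)C)C(C)C)c2c(c1)OC(c1ccc(OC)c(OC)c1C/C=C(\C)CCC=C(C)C)CC2=O
F2 | step 5 | 2-{2-[(2E)-3,7-dimethylocta-2,6-dien-1-yl]-3,4-dimethoxyphenyl}-7-methoxy-5-(triisopropylsilyloxy)-4H-chromen-4-one | COc1cc(O[Si](C(C)C)(C(C)C)C(C)C)c2c(c1)oc(-c1ccc(OC)c(OC)c1C/C=C(\C)CCC=C(C)C)cc2=O
F3 | step 4 | {1-[2-({2-[(2E)-3,7-dimethylocta-2,6-dien-1-yl]-3,4-dimethoxyphenyl}methoxy)-4-methoxy-6-(triisopropylsilyloxy)phenyl]ethenyloxy}trimethylsilane | C=C(O[Si](C)(C)C)c1c(O[Si](C(C)C)(C(C)C)C(C)C)cc(OC)cc1OCc1ccc(OC)c(OC)c1C/C=C(\C)CCC=C(C)C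
F4 | step 4 | 2-bromo-1-[2-({2-[(2E)-3,7-dimethylocta-2,6-dien-1-yl]-3,4-dimethoxyphenyl}methoxy)-4-methoxy-6-(triisopropylsilyloxy)phenyl]ethan-1-one | BrCC(=O)c1c(O[Si](C(C)C)(C(C)C)C(C)C)cc(OC)cc1OCc1ccc(OC)c(OC)c1C/C=C(\C)CCC=C(C)C
F5 | step 1 | (2-iodo-3,4-dimethoxyphenyl)methanol | COc1ccc(CO)c(I)c1OC
F6 | step 1 | tributyl[(2E)-3,7-dimethylocta-2,6-dien-1-yl]stannane | CCCC[Sn](CCCC)(CCCC)C/C=C(\C)CCC=C(C)C
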